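**Retrosynthetic overview**

1. Lupulone 16 has one ring, numbered here C1 (ketone), C2 (mono-prenyl), C3, C4 (isovaleryl-bearing), C5, C6 (gem-diprenyl). The route rests on C4 being the central carbon of a 1,3-diketone (the C5 carbonyl and the isovaleryl carbonyl) that can reach the acyl carbon C3, so C3–C4 is made by a Claisen-type C-acylation, as in the biosynthesis.
2. The acyl donor at C3 is acylketene 15, stored in precursor 14 as a 1,3-dioxin-4-one that holds C1–C3 and the C2 prenyl group; heat expels acetone.
3. 14 comes from methyl ketone 10 by aldol addition to isovaleraldehyde 11 and oxidation (C4–isovaleryl bond); 10 comes from keto-dioxinone 7 by double prenylation, which sets quaternary C6 before ring closure.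
4. 7 comes from 5-prenyl dioxinone 4 by γ-acetylation (C5–C6 bond); 4 comes from 2,2,6-trimethyl-4H-1,3-dioxin-4-one 1 by iodination and Stille prenylation.
5. Ring order: the dioxinone ring is carried from 1 as a mask and is destroyed in step 7, where the carbocycle, the only ring of the target, is formed last.

Key step: step 7

Remark: labels C1–C6 always mean the lupulone ring and dioxinone ring atoms are called "position n"; lupulone is drawn as one enol tautomer and should be isolated as the tautomer mixture; 9 and 13 are racemic at centres that later steps erase; stannane 3 is taken as commercial.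

**Route**

Step 1
Reactants: 1 2,2,6-trimethyl-4H-1,3-dioxin-4-one
Product: 2 5-iodo-2,2,6-trimethyl-4H-1,3-dioxin-4-one
Conditions: NIS (1.1 equiv), AcOH, rt, dark
Reagents that add atoms: N-iodosuccinimide, O=C1CCC(=O)N1I
Why: Electrophilic iodination of the β-alkoxy enoate at its nucleophilic α-carbon (position 5), an enol-ether-type halogenation that is an established way to 5-halodioxinones.

Step 2
Reactants: 2 5-iodo-2,2,6-trimethyl-4H-1,3-dioxin-4-one; 3 tributyl(3-methylbut-2-en-1-yl)stannane
Product: 4 2,2,6-trimethyl-5-(3-methylbut-2-en-1-yl)-4H-1,3-dioxin-4-one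
Conditions: Pd(PPh3)4 (5 mol %), DMF, 60 °C, degassed
Reagents that add atoms: tributyl(3-methylbut-2-en-1-yl)stannane 3, CCCC[Sn](CCCC)(CCCC)CC=C(C)C
Why: Stille coupling of an α-iodo enoate with an allylic stannane should join the prenyl group through its unsubstituted terminus, at a temperature below that at which the dioxinone cycloreverts.

Step 3
Reactants: 4 2,2,6-trimethyl-5-(3-methylbut-2-en-1-yl)-4H-1,3-dioxin-4-one; 5 1-acetylimidazole
Product: 7 2,2-dimethyl-5-(3-methylbut-2-en-1-yl)-6-(2-oxopropyl)-4H-1,3-dioxin-4-one, via lithium dienolate 6 (not isolated)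
Conditions: LiN(SiMe3)2 (2.1 equiv), THF, −78 °C; then 1-acetylimidazole (1.0 equiv), −78 → −40 °C; AcOH quench
Reagents that add atoms: 1-acetylimidazole 5, CC(=O)n1ccnc1
Why: γ-Deprotonation of the 6-methyl group gives the vinylogous ester dienolate, which undergoes Claisen-type C-acylation at its exocyclic carbon by the acyl imidazole, the second equivalent of base absorbing the more acidic product.

Step 4
Reactants: 7 2,2-dimethyl-5-(3-methylbut-2-en-1-yl)-6-(2-oxopropyl)-4H-1,3-dioxin-4-one; 8 prenyl bromide (1-bromo-3-methylbut-2-ene)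
Product: 10 2,2-dimethyl-5-(3-methylbut-2-en-1-yl)-6-[6-methyl-3-(3-methylbut-2-en-1-yl)-2-oxohept-5-en-3-yl]-4H-1,3-dioxin-4-one, via mono-prenyl ketone 9 (not isolated)
Conditions: NaH (2.2 equiv), prenyl bromide (2.4 equiv), THF, 0 → 40 °C
Reagents that add atoms: prenyl bromide 8, CC(C)=CCBr
Why: Double enolate C-alkylation of the methylene activated by the ketone and, vinylogously, by the dioxinone ester (as in the α,α-dialkylation of aryl- or vinyl-acetones) should set quaternary C6, with the soft allylic bromide and the tight sodium ion pair in THF favouring carbon over oxygen.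

Step 5
Reactants: 10 2,2-dimethyl-5-(3-methylbut-2-en-1-yl)-6-[6-methyl-3-(3-methylbut-2-en-1-yl)-2-oxohept-5-en-3-yl]-4H-1,3-dioxin-4-one; 11 isovaleraldehyde (3-methylbutanal)
Product: 13 rac-6-[4-hydroxy-6-methyl-1,1-bis(3-methylbut-2-en-1-yl)-2-oxoheptyl]-2,2-dimethyl-5-(3-methylbut-2-en-1-yl)-4H-1,3-dioxin-4-one, via lithium enolate 12 (not isolated)
Conditions: LiN(i-Pr)2 (1.1 equiv), THF, −78 °C; then isovaleraldehyde, −78 °C; AcOH quench at −78 °C
Reagents that add atoms: isovaleraldehyde 11, CC(C)CC=O
Why: Aldol addition of the kinetic lithium enolate is regiochemically unambiguous because the methyl group is the only enolisable position of the ketone (the other α-carbon is quaternary); the carbinol centre forms as a racemate and is erased in step 6.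

Step 6
Reactants: 13 rac-6-[4-hydroxy-6-methyl-1,1-bis(3-methylbut-2-en-1-yl)-2-oxoheptyl]-2,2-dimethyl-5-(3-methylbut-2-en-1-yl)-4H-1,3-dioxin-4-one
Product: 14 2,2-dimethyl-5-(3-methylbut-2-en-1-yl)-6-[6-methyl-1,1-bis(3-methylbut-2-en-1-yl)-2,4-dioxoheptyl]-4H-1,3-dioxin-4-one
Conditions: Dess–Martin periodinane (1.2 equiv), CH2Cl2, 0 °C → rt
Reagents that add atoms: none
Why: Dess–Martin oxidation turns the β-hydroxy ketone into the 1,3-diketone under near-neutral conditions that should spare the prenyl alkenes and the dioxinone and avoid base-induced retro-aldol cleavage.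

Step 7
Reactants: 14 2,2-dimethyl-5-(3-methylbut-2-en-1-yl)-6-[6-methyl-1,1-bis(3-methylbut-2-en-1-yl)-2,4-dioxoheptyl]-4H-1,3-dioxin-4-one
Product: 16 lupulone, via acylketene 15 (not isolated)
Conditions: DMAP (20 mol %), toluene (0.01 M), argon, 110 °C; then 1 M HCl wash
Reagents that add atoms: none
Why: At 110 °C the dioxinone ring of 14 undergoes retro-[4+2] loss of acetone to give acylketene 15; after rotation about the C1–C2 bond its sp carbon (C3) lies over C4, the nucleophilic central carbon of the enolised C5/isovaleryl 1,3-diketone, which adds in the plane of the ketene, and proton transfer gives the conjugated, hydrogen-bonded triketone enol. The closest known chemistry is the C-acylation of enolised 1,3-dicarbonyl compounds by dioxinone-derived acylketenes and the DMAP-mediated conversion of 1,3-dione enol esters into 2-acyl-1,3-diones, applied here within one molecule. The six-membered carbocycle C1–C6 closes in a 6-(enolendo)-exo-dig mode, helped by the gem-diprenyl (Thorpe–Ingold) compression at C6. No stereocentre is created, since C6 carries two identical prenyl groups and C2 and C4 end as sp2 enol carbons. The selectivity needed is C- over O-acylation (attack by the C5 enol oxygen would give an isomeric six-membered enol lactone); it is secured by the greater stability of the triketone and by DMAP, which reopens any enol lactone to an acylpyridinium–diketonate pair that recloses at carbon, while C4 is the only carbon nucleophile within reach because C6 is quaternary and C2 bears no hydrogen until the ring is closed. No alkoxide is present, so the non-enolisable C1–C6–C5 dicarbonyl unit is not exposed to retro-Claisen cleavage, and high dilution under argon should suppress ketene dimerisation and air oxidation of the product.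

**Compound list**

1 | 2,2,6-trimethyl-4H-1,3-dioxin-4-one | CC1=CC(=O)OC(C)(C)O1 | starting material
2 | 5-iodo-2,2,6-trimethyl-4H-1,3-dioxin-4-one | CC1=C(I)C(=O)OC(C)(C)O1 | intermediate
3 | tributyl(3-methylbut-2-en-1-yl)stannane | CCCC[Sn](CCCC)(CCCC)CC=C(C)C | starting material
4 | 2,2,6-trimethyl-5-(3-methylbut-2-en-1-yl)-4H-1,3-dioxin-4-one | CC1=C(CC=C(C)C)C(=O)OC(C)(C)O1 | intermediate
5 | 1-acetylimidazole | CC(=O)n1ccnc1 | starting material
6 | lithium 2,2-dimethyl-6-methylidene-5-(3-methylbut-2-en-1-yl)-6H-1,3-dioxin-4-olate (lithium dienolate of 4) | [Li+].C=C1OC(C)(C)OC([O-])=C1CC=C(C)C | intermediate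
7 | 2,2-dimethyl-5-(3-methylbut-2-en-1-yl)-6-(2-oxopropyl)-4H-1,3-dioxin-4-one | CC(=O)CC1=C(CC=C(C)C)C(=O)OC(C)(C)O1 | intermediate
8 | prenyl bromide (1-bromo-3-methylbut-2-ene) | CC(C)=CCBr | starting material
9 | rac-2,2-dimethyl-5-(3-methylbut-2-en-1-yl)-6-(6-methyl-2-oxohept-5-en-3-yl)-4H-1,3-dioxin-4-one (mono-prenyl ketone) | CC(=O)C(CC=C(C)C)C1=C(CC=C(C)C)C(=O)OC(C)(C)O1 | intermediate
10 | 2,2-dimethyl-5-(3-methylbut-2-en-1-yl)-6-[6-methyl-3-(3-methylbut-2-en-1-yl)-2-oxohept-5-en-3-yl]-4H-1,3-dioxin-4-one | CC(=O)C(CC=C(C)C)(CC=C(C)C)C1=C(CC=C(C)C)C(=O)OC(C)(C)O1 | intermediate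
11 | isovaleraldehyde (3-methylbutanal) | CC(C)CC=O | starting material
12 | lithium enolate of 10 (lithium 3-[2,2-dimethyl-5-(3-methylbut-2-en-1-yl)-4-oxo-4H-1,3-dioxin-6-yl]-6-methyl-3-(3-methylbut-2-en-1-yl)hepta-1,5-dien-2-olate) | [Li+].C=C([O-])C(CC=C(C)C)(CC=C(C)C)C1=C(CC=C(C)C)C(=O)OC(C)(C)O1 | intermediate
13 | rac-6-[4-hydroxy-6-methyl-1,1-bis(3-methylbut-2-en-1-yl)-2-oxoheptyl]-2,2-dimethyl-5-(3-methylbut-2-en-1-yl)-4H-1,3-dioxin-4-one | CC(C)CC(O)CC(=O)C(CC=C(C)C)(CC=C(C)C)C1=C(CC=C(C)C)C(=O)OC(C)(C)O1 | intermediate
14 | 2,2-dimethyl-5-(3-methylbut-2-en-1-yl)-6-[6-methyl-1,1-bis(3-methylbut-2-en-1-yl)-2,4-dioxoheptyl]-4H-1,3-dioxin-4-one | CC(C)CC(=O)CC(=O)C(CC=C(C)C)(CC=C(C)C)C1=C(CC=C(C)C)C(=O)OC(C)(C)O1 | intermediate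
15 | 9-methyl-2,4,4-tris(3-methylbut-2-en-1-yl)dec-1-ene-1,3,5,7-tetrone (acylketene) | O=C=C(CC=C(C)C)C(=O)C(CC=C(C)C)(CC=C(C)C)C(=O)CC(=O)CC(C)C | intermediate
16 | lupulone | CC(C)=CCC1=C(O)C(C(=O)CC(C)C)=C(O)C(CC=C(C)C)(CC=C(C)C)C1=O | target

**Step count**

Total steps: 7. Longest linear sequence: 7 steps (1 → 16).

**Steps most likely to fail**

Step 7. The enol oxygen at C5 may capture the ketene faster than C4 and the resulting enol lactone may not re-equilibrate; the ketene may also be lost to dimerisation or to [2+2] cycloaddition with a prenyl alkene before C4 reaches it. The fallback sets out from 14 and separates ketene capture from ring closure. 14 is heated in toluene at 110 °C in a sealed vessel with methanol (5 equiv), so that the external alcohol intercepts the acylketene and gives racemic methyl 9-methyl-2,4,4-tris(3-methylbut-2-en-1-yl)-3,5,7-trioxodecanoate F1. F1 is then closed by a Dieckmann-type Claisen condensation with KOt-Bu (3 equiv) in THF at 0 °C → rt, followed by a citric acid quench. Deprotonation of both β-dicarbonyl units shields the C1 and C5 carbonyls from nucleophilic attack, and the hindered alkoxide keeps retro-Claisen cleavage down. Both operations are known reaction types (alcohol capture of dioxinone-derived acylketenes; base-mediated Claisen cyclisation of 3,5,7-triketo esters to acylphloroglucinol-type triketones). The fallback returns to the route at 16.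

Step 4. The hindered enolate of mono-prenyl ketone 9 may alkylate on oxygen, the second alkylation may stall, or alkylation may stray to the methyl group of the ketone. The fallback sets out from 7 and replaces the SN2 alkylation by a Tsuji–Trost allylic alkylation: Pd(PPh3)4 (5 mol %) and methyl (3-methylbut-2-en-1-yl) carbonate (COC(=O)OCC=C(C)C, 2.5 equiv) in THF at 40 °C. The soft stabilised carbanion should attack the unsubstituted terminus of the prenyl–palladium complex, and O-allylated material re-ionises under the catalyst and is funnelled to carbon. The sequence passes through the same mono-prenyl ketone 9 and returns at 10; it makes no new compound (F0).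

Step 2. Allylic transposition during transmetalation may deliver the 1,1-dimethylallyl isomer, and protodeiodination or slow turnover may intervene at the mild temperature the dioxinone demands. The fallback sets out from 2 and reverses the polarity of the coupling. Iodine–magnesium exchange with i-PrMgCl·LiCl in THF at −40 °C gives chloro(2,2,6-trimethyl-4-oxo-4H-1,3-dioxin-5-yl)magnesium F2. Transmetalation with ZnCl2 gives chloro(2,2,6-trimethyl-4-oxo-4H-1,3-dioxin-5-yl)zinc F3. Negishi-type coupling of F3 with prenyl bromide 8 under Pd(PPh3)4 (3 mol %) at 0 °C → rt should join the alkenyl group to the unsubstituted allyl terminus. The fallback returns at 4.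

**Further compounds**

F1 | step 7 | methyl 9-methyl-2,4,4-tris(3-methylbut-2-en-1-yl)-3,5,7-trioxodecanoate (racemic) | COC(=O)C(CC=C(C)C)C(=O)C(CC=C(C)C)(CC=C(C)C)C(=O)CC(=O)CC(C)C
F0 | step 4 | none | none
F2 | step 2 | chloro(2,2,6-trimethyl-4-oxo-4H-1,3-dioxin-5-yl)magnesium | CC1=C([Mg]Cl)C(=O)OC(C)(C)O1
F3 | step 2 | chloro(2,2,6-trimethyl-4-oxo-4H-1,3-dioxin-5-yl)zinc | CC1=C([Zn]Cl)C(=O)OC(C)(C)O1
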